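The earlier runs and the new flask were computed from invented constants; noise was put on by code.

Count turnovers. I divide the target by the enzyme loading, so that flasks with different loadings can stand side by side.

| setting | Friday's | Tuesday's | red | amber |
|---|---|---|---|---|
| starting material | 19 mM (in portions, 4) | 19 mM (in portions, 4) | 19 mM (in portions, 4) | 19 mM |
| second substrate | 1.1 equiv | 1.1 equiv | 1.10 equiv | 1.10 equiv |
| free enzyme | 0.0087 mol% | 0.011 mol% | 0.01 mol% | 0.015 mol% |
| remark | run made earlier; portions every 50 s | run made earlier; portions every 50 s | the portions of starting material follow each other after 50 s, the first at the start | everything together at the start |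
| time |  |  | 3.0 min | 3.0 min |

- Friday's (time / min: target / %, starting material / %): 0.250: 9.8, 13.9; 0.833: 21.9, 1.0; 1.33: 35.9, 9.3; 2.00: 47.9, 15.8; 3.00: 62.4, 12.4
- Tuesday's (time / min: target / %, starting material / %): 0.667: 22.3, 2.3; 1.33: 39.0, 5.8; 2.00: 52.2, 12.9; 2.50: 60.9, 0.7; 3.00: 69.3, 11.1

(readings scatter by 0.5 percentage points)

- which of the two ends with the higher amount of target, in percent of the starting material charged ("neither" if they lie within 2 percentage points) (red / amber / neither)
- target at the end, in percent of the starting material charged, red
- target at the end, in percent of the starting material charged, amber



Friday's first reading gives the speed at the start, and its last minute gives the speed late in the run: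

start: 4510 min⁻¹
late: 1670 min⁻¹
slowing: a factor of 2.70

If the rate follows the second substrate left, Friday's target has used enough of it to give a factor of about 2.31. I leave the remaining factor of 1.17 to whatever opens the gap in Friday's balance, which ends 25 percentage points short of the charge.

The starting speed times the length of Friday's run is 13500 turnovers. I call the average of the two runs the turnover budget: the turnover number of a run of this length at this charge of second substrate, 6740. That is half of the product above.

target = budget × enzyme loading
red: 67.4 %
amber: 101 % of the charge

Amber's budget is more than the whole charge, so, as my own estimate, I subtract Friday's gap and expect 74.8 %, more than red.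

The forecast says red, with 66 % for red and 60 % for amber: “dosing probably wins narrowly”. My amber stands above its figure.

The flasks give amber, with 66.7 % for red and 72.3 % for amber.

    starting material + free enzyme ⇌ first complex (K = 117 M⁻¹, k = 4.55 × 10⁵ M⁻¹ s⁻¹)
    first complex → loaded enzyme + first product (k = 690 s⁻¹)
    second substrate + loaded enzyme ⇌ second complex (K = 25.0 M⁻¹, k = 2.15 × 10⁵ M⁻¹ s⁻¹)
    second complex → free enzyme + target (k = 442 s⁻¹)
    starting material + target → side product (k = 0.687 M⁻¹ s⁻¹)
    free enzyme ⇌ dormant form (K = 0.430, k = 0.00974 s⁻¹)

Counted the same way, red ends at 6670 turnovers. Amber ends at 4820, with 0 % of its starting material left. The neighbour of red charged with 0.660 equiv of second substrate reaches 44.2 % target, which is 4420 turnovers against the budget of 6740. It ends with 11.1 % of its second substrate left and 87.5 % of the catalyst standing as loaded enzyme.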